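**Strategy.** Stenine numbering is used. The tertiary carbinol C1 next to the enamine carbon C9a marks the carbocycle (C1, C9a, C9, C10, C11, C12) as a masked 2-hydroxycyclohexanone. This ketol is traced back, by an α-ketol shift, to a 1-acylcyclopentanol on a cis-fused bicyclic lactone. In one operation C12 migrates from C9a to the acyl carbon C1: the cyclopentane becomes the six-membered ring, the C1 stereocentre is set, and the ketone arrives γ to nitrogen. A temporary tert-butyl ester on C9 blocks the competing migration; acid later removes it as CO2 while freeing the amine, which closes the pyrroline and azepine rings.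

Key step: step 15

Remark: numbering is N4, C1–C3 (pyrrolidine), C5–C8 (azepane chain), C9=C9a (enamine), C10–C12 (carbocycle), C13 (α-carbon of the ring lactone), C18–C20 (side-chain lactone); compounds 1, 13, 14 and 16 are assumed to be purchasable, and 4-chlorobutylmagnesium bromide is used as a prepared solution.

**Step 1**
Reactants: 1 (4S)-4-[(tert-butyldimethylsilyl)oxy]cyclopent-2-en-1-one
Product: 3 (1R,4S)-4-[(tert-butyldimethylsilyl)oxy]-1-ethylcyclopent-2-en-1-yl acetate, via bromomagnesium alkoxide 2 (not isolated)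
Conditions: EtMgBr, CeCl3, THF, −78 °C; then Ac2O, −78 °C to rt
Reagents that add atoms: ethylmagnesium bromide, CC[Mg]Br; acetic anhydride, CC(=O)OC(C)=O
Why: 1,2-addition of the cerium-modified Grignard reagent should occur anti to the C4 silyloxy group, so the tertiary alkoxide is cis to the silyl ether and is acetylated in the same flask.

**Step 2**
Reactants: 3 (1R,4S)-4-[(tert-butyldimethylsilyl)oxy]-1-ethylcyclopent-2-en-1-yl acetate
Product: 6 2-[(1R,5S)-5-[(tert-butyldimethylsilyl)oxy]-3-ethylcyclopent-2-en-1-yl]acetic acid, via silyl ketene acetal 4 (not isolated), via trimethylsilyl ester 5 (not isolated)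
Conditions: LiN(iPr)2, Me3SiCl, Et3N, THF, −78 °C to 65 °C; then aq. citric acid
Reagents that add atoms: none
Why: the Ireland–Claisen rearrangement is suprafacial, so the acetic acid chain arrives at C12 on the face the acetate leaves (cis to the silyl ether), which transfers the carbinol chirality to C12 and leaves the C10=C11 alkene bearing the ethyl group.

**Step 3**
Reactants: 6 2-[(1R,5S)-5-[(tert-butyldimethylsilyl)oxy]-3-ethylcyclopent-2-en-1-yl]acetic acid
Product: 7 (3aR,4S,6R,6aR)-4-[(tert-butyldimethylsilyl)oxy]-6-ethylhexahydro-2H-cyclopenta[b]furan-2-one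
Conditions: 9-mesityl-10-methylacridinium tetrafluoroborate (5 mol %), PhSH (20 mol %), 2,6-lutidine (20 mol %), 1,2-dichloroethane, 450 nm LEDs, rt
Reagents that add atoms: none
Why: acridinium photoredox anti-Markovnikov hydrolactonization (alkene radical cation, 5-exo attack of the carboxylate at the less substituted C11, then hydrogen-atom transfer from PhSH to the tertiary C10 radical on the convex face) should give the cis-fused γ-lactone with the ethyl group on the concave face.

**Step 4**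
Reactants: 7 (3aR,4S,6R,6aR)-4-[(tert-butyldimethylsilyl)oxy]-6-ethylhexahydro-2H-cyclopenta[b]furan-2-one
Product: 8 (3R,3aR,4S,6R,6aR)-4-[(tert-butyldimethylsilyl)oxy]-6-ethyl-3-methylhexahydro-2H-cyclopenta[b]furan-2-one
Conditions: LiN(iPr)2, THF, −78 °C; MeI
Reagents that add atoms: iodomethane, CI
Why: alkylation of the lactone enolate should take place on the convex face of the cis-fused bicycle, which places the C13 methyl group exo (13R).

**Step 5**
Reactants: 8 (3R,3aR,4S,6R,6aR)-4-[(tert-butyldimethylsilyl)oxy]-6-ethyl-3-methylhexahydro-2H-cyclopenta[b]furan-2-one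
Product: 10 (3R,3aR,6R,6aR)-6-ethyl-3-methyltetrahydro-2H-cyclopenta[b]furan-2,4(3H)-dione, via alcohol 9 (not isolated)
Conditions: HF (48% aq.), MeCN, rt; then CrO3, H2SO4, acetone, 0 °C
Reagents that add atoms: none
Why: acidic desilylation followed by Jones oxidation of the secondary alcohol gives the cyclopentanone under conditions that avoid base-induced β-elimination of the lactone oxygen.

**Step 6**
Reactants: 10 (3R,3aR,6R,6aR)-6-ethyl-3-methyltetrahydro-2H-cyclopenta[b]furan-2,4(3H)-dione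
Product: 11 tert-butyl (3R,3aR,5R,6R,6aR)-6-ethyl-3-methyl-2,4-dioxohexahydro-2H-cyclopenta[b]furan-5-carboxylate (C5 epimerisable)
Conditions: LiN(SiMe3)2 (2.2 equiv), THF, −78 °C; Boc2O; then 1 M HCl
Reagents that add atoms: di-tert-butyl dicarbonate, CC(C)(C)OC(=O)OC(=O)OC(C)(C)C
Why: kinetic deprotonation at the less hindered C9 methylene and Claisen-type C-acylation (the second equivalent of base stores the product as its enolate) installs the ester that later activates and blocks C9.

**Step 7**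
Reactants: 11 tert-butyl (3R,3aR,5R,6R,6aR)-6-ethyl-3-methyl-2,4-dioxohexahydro-2H-cyclopenta[b]furan-5-carboxylate
Product: 12 tert-butyl (3R,3aR,6R,6aR)-6-ethyl-3-methyl-2-oxo-4-(trifluoromethanesulfonyloxy)-3,3a,6,6a-tetrahydro-2H-cyclopenta[b]furan-5-carboxylate
Conditions: Tf2O, iPr2NEt, CH2Cl2, −78 °C
Reagents that add atoms: trifluoromethanesulfonic anhydride, O=S(=O)(OS(=O)(=O)C(F)(F)F)C(F)(F)F
Why: O-triflation of the β-keto ester enol, which can only form toward C9, gives the tetrasubstituted enol triflate regiospecifically.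

**Step 8**
Reactants: 13 2-[(tert-butyldimethylsilyl)oxy]acetaldehyde; 14 (R)-2-methylpropane-2-sulfinamide
Product: 15 (R,E)-N-{2-[(tert-butyldimethylsilyl)oxy]ethylidene}-2-methylpropane-2-sulfinamide
Conditions: CuSO4, CH2Cl2, rt
Reagents that add atoms: none
Why: condensation of the aldehyde with the sulfinamide (Ellman imine formation, CuSO4 as dehydrating agent) gives the E-sulfinimine.

**Step 9**
Reactants: 16 3-methylfuran-2(5H)-one; 15 (R,E)-N-{2-[(tert-butyldimethylsilyl)oxy]ethylidene}-2-methylpropane-2-sulfinamide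
Product: 18 (R)-N-[(1S)-2-[(tert-butyldimethylsilyl)oxy]-1-[(2S)-4-methyl-5-oxo-2,5-dihydrofuran-2-yl]ethyl]-2-methylpropane-2-sulfinamide, via silyloxyfuran 17 (not isolated)
Conditions: 16, tBuMe2SiOTf, Et3N, CH2Cl2, 0 °C; then 15, Me3SiOTf (20 mol %), −78 °C
Reagents that add atoms: none
Why: soft enolisation gives the 2-silyloxyfuran, whose Lewis-acid-promoted vinylogous Mukaiyama–Mannich addition through an open transition state should attack the imine face anti to the tert-butyl group (C3 S) and give the threo (N/O syn) butenolide usual for silyloxyfurans (C18 S).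

**Step 10**
Reactants: 18 (R)-N-[(1S)-2-[(tert-butyldimethylsilyl)oxy]-1-[(2S)-4-methyl-5-oxo-2,5-dihydrofuran-2-yl]ethyl]-2-methylpropane-2-sulfinamide
Product: 20 tert-butyl N-[(1S)-2-hydroxy-1-[(2S)-4-methyl-5-oxo-2,5-dihydrofuran-2-yl]ethyl]carbamate, via amino alcohol hydrochloride 19 (not isolated)
Conditions: HCl (4 M in dioxane), MeOH, 0 °C; evaporate; Boc2O, NaHCO3, THF/H2O
Reagents that add atoms: di-tert-butyl dicarbonate, CC(C)(C)OC(=O)OC(=O)OC(C)(C)C
Why: acidic methanolysis cleaves both the N-sulfinyl and the O-silyl group, and the ammonium salt is capped as the Boc carbamate before the free amine can attack the butenolide.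

**Step 11**
Reactants: 20 tert-butyl N-[(1S)-2-hydroxy-1-[(2S)-4-methyl-5-oxo-2,5-dihydrofuran-2-yl]ethyl]carbamate
Product: 21 tert-butyl N-[(1S)-2-hydroxy-1-[(2S,4S)-4-methyl-5-oxooxolan-2-yl]ethyl]carbamate
Conditions: H2 (1 atm), Rh/Al2O3, EtOAc, rt
Reagents that add atoms: none
Why: heterogeneous hydrogenation should deliver hydrogen to the butenolide face opposite the C18 substituent, giving the cis-2,4-disubstituted lactone (C20 S) without hydrogenolysis of the allylic C–O bond.

**Step 12**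
Reactants: 21 tert-butyl N-[(1S)-2-hydroxy-1-[(2S,4S)-4-methyl-5-oxooxolan-2-yl]ethyl]carbamate
Product: 22 tert-butyl N-[(1R)-2-iodo-1-[(2S,4S)-4-methyl-5-oxooxolan-2-yl]ethyl]carbamate
Conditions: I2, PPh3, imidazole, CH2Cl2, 0 °C
Reagents that add atoms: iodine, II
Why: Appel-type iodination of the primary alcohol, as used for Boc-serine esters, gives the β-amido iodide without touching the stereocentres.

**Step 13**
Reactants: 12 tert-butyl (3R,3aR,6R,6aR)-6-ethyl-3-methyl-2-oxo-4-(trifluoromethanesulfonyloxy)-3,3a,6,6a-tetrahydro-2H-cyclopenta[b]furan-5-carboxylate; 22 tert-butyl N-[(1R)-2-iodo-1-[(2S,4S)-4-methyl-5-oxooxolan-2-yl]ethyl]carbamate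
Product: 24 tert-butyl (3R,3aS,6R,6aR)-4-{(3S)-3-[(tert-butoxycarbonyl)amino]-3-[(2S,4S)-4-methyl-5-oxooxolan-2-yl]propanoyl}-6-ethyl-3-methyl-2-oxo-3,3a,6,6a-tetrahydro-2H-cyclopenta[b]furan-5-carboxylate, via organozinc iodide 23 (not isolated)
Conditions: 22, Zn dust (Me3SiCl-activated), DMF, rt; then 12, CO (1 atm), Pd(PPh3)4 (5 mol %), LiCl, THF, 50 °C
Reagents that add atoms: carbon monoxide, [C-]#[O+]
Why: zinc insertion gives a carbamate-stabilised β-amido alkylzinc (Jackson-type reagent), and carbonylative Negishi coupling (oxidative addition of the enol triflate, CO insertion, transmetalation, reductive elimination) forms the ketone with C1 coming from CO.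

**Step 14**
Reactants: 24 tert-butyl (3R,3aS,6R,6aR)-4-{(3S)-3-[(tert-butoxycarbonyl)amino]-3-[(2S,4S)-4-methyl-5-oxooxolan-2-yl]propanoyl}-6-ethyl-3-methyl-2-oxo-3,3a,6,6a-tetrahydro-2H-cyclopenta[b]furan-5-carboxylate
Product: 26 tert-butyl (3R,3aR,4S,5S,6R,6aR)-4-{(3S)-3-[(tert-butoxycarbonyl)amino]-3-[(2S,4S)-4-methyl-5-oxooxolan-2-yl]propanoyl}-5-(4-chlorobutyl)-6-ethyl-4-hydroxy-3-methyl-2-oxohexahydro-2H-cyclopenta[b]furan-5-carboxylate, via silyl enol ether 25 (not isolated)
Conditions: Cl(CH2)4MgBr (3 equiv), CuBr·SMe2 (20 mol %), Me3SiCl, THF, −78 °C; crude 25, mCPBA, NaHCO3, CH2Cl2, 0 °C; then citric acid, MeOH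
Reagents that add atoms: 4-chlorobutylmagnesium bromide, ClCCCC[Mg]Br; 3-chloroperoxybenzoic acid, OOC(=O)c1cccc(Cl)c1
Why: copper-catalysed, Me3SiCl-accelerated 1,4-addition should occur at C9 (β to the ketone, the stronger acceptor) anti to the C10 ethyl group, and Rubottom oxidation of the resulting silyl enol ether should occur on the convex face away from C13 and the ester, so the hydroxyl ends cis to H-12 and the acyl group on the concave face.

**Step 15**
Reactants: 26 tert-butyl (3R,3aR,4S,5S,6R,6aR)-4-{(3S)-3-[(tert-butoxycarbonyl)amino]-3-[(2S,4S)-4-methyl-5-oxooxolan-2-yl]propanoyl}-5-(4-chlorobutyl)-6-ethyl-4-hydroxy-3-methyl-2-oxohexahydro-2H-cyclopenta[b]furan-5-carboxylate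
Product: 27 tert-butyl (3R,3aR,4S,6S,7R,7aR)-4-{(2S)-2-[(tert-butoxycarbonyl)amino]-2-[(2S,4S)-4-methyl-5-oxooxolan-2-yl]ethyl}-6-(4-chlorobutyl)-7-ethyl-4-hydroxy-3-methyl-2,5-dioxooctahydro-1-benzofuran-6-carboxylate
Conditions: Al(OtBu)3 (1.5 equiv), toluene, 80 °C
Reagents that add atoms: none
Why: The aluminium alkoxide of the tertiary carbinol chelates the adjacent ketone (cisoid O–C–C=O), and the ring bond C9a–C12, held nearly parallel to the carbonyl π* orbital, shifts with its electron pair to the acyl carbon C1 while the carbinol carbon becomes the C9a ketone (α-ketol or acyloin rearrangement, as in the D-homoannulation of 17α-hydroxy-20-ketosteroids). The six-membered ring is not closed from a chain but arises by this 1,2-shift, which inserts C1 between C9a and C12 of the cyclopentane (ring enlargement by one atom). C12 migrates with retention, and the new stereocentre C1 is set by the chelate: because the acyl group sits on the concave face and the hydroxyl on the convex face, C2 ends on the concave face cis to C13 and the new hydroxyl cis to H-12 (1S). The step needs migration of C12 and not of C9; C9 is fully substituted and carries the electron-withdrawing tert-butyl ester, which makes it both the more hindered and the electron-poorer, hence the poorer migrating carbon. Relief of the congestion between two adjacent fully substituted carbons and the change from cyclopentane to cyclohexanone should make the shift downhill.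

**Step 16**
Reactants: 27 tert-butyl (3R,3aR,4S,6S,7R,7aR)-4-{(2S)-2-[(tert-butoxycarbonyl)amino]-2-[(2S,4S)-4-methyl-5-oxooxolan-2-yl]ethyl}-6-(4-chlorobutyl)-7-ethyl-4-hydroxy-3-methyl-2,5-dioxooctahydro-1-benzofuran-6-carboxylate
Product: 30 target alkaloid CNP0179500.2 (1S,3S,10R,11R,12R,13R,18S,20S), via amino keto acid salt 28 (not isolated), via cyclic imine 29 (not isolated)
Conditions: CF3CO2H, CH2Cl2, rt; evaporate; MeCN, 60 °C; then NaI (cat.), iPr2NEt, 75 °C
Reagents that add atoms: none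
Why: acid cleaves the Boc group and the tert-butyl ester, the β-keto acid decarboxylates and the γ-amino ketone condenses to the 1-pyrrolinium salt, and after neutralisation the imine nitrogen is alkylated by the pendant halide (Finkelstein, 7-exo-tet) and the iminium loses H-9 to give the enamine, the only tautomer possible because C1 is quaternary.

**Compound list**

1 | (4S)-4-[(tert-butyldimethylsilyl)oxy]cyclopent-2-en-1-one | O=C1C=C[C@@H](O[Si](C)(C)C(C)(C)C)C1 | starting material
2 | bromomagnesium (1R,4S)-4-[(tert-butyldimethylsilyl)oxy]-1-ethylcyclopent-2-en-1-olate | CC[C@]1(O[Mg]Br)C=C[C@@H](O[Si](C)(C)C(C)(C)C)C1 | intermediate (not isolated)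
3 | (1R,4S)-4-[(tert-butyldimethylsilyl)oxy]-1-ethylcyclopent-2-en-1-yl acetate | CC[C@]1(OC(C)=O)C=C[C@@H](O[Si](C)(C)C(C)(C)C)C1 | intermediate
4 | trimethylsilyl ketene acetal of acetate 3 | CC[C@]1(OC(=C)O[Si](C)(C)C)C=C[C@@H](O[Si](C)(C)C(C)(C)C)C1 | intermediate (not isolated)
5 | trimethylsilyl 2-[(1R,5S)-5-[(tert-butyldimethylsilyl)oxy]-3-ethylcyclopent-2-en-1-yl]acetate | C[Si](C)(C)OC(=O)C[C@@H]1C=C(CC)C[C@@H]1O[Si](C)(C)C(C)(C)C | intermediate (not isolated)
6 | 2-[(1R,5S)-5-[(tert-butyldimethylsilyl)oxy]-3-ethylcyclopent-2-en-1-yl]acetic acid | OC(=O)C[C@@H]1C=C(CC)C[C@@H]1O[Si](C)(C)C(C)(C)C | intermediate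
7 | (3aR,4S,6R,6aR)-4-[(tert-butyldimethylsilyl)oxy]-6-ethylhexahydro-2H-cyclopenta[b]furan-2-one | O=C1C[C@@H]2[C@H](O1)[C@H](CC)C[C@@H]2O[Si](C)(C)C(C)(C)C | intermediate
8 | (3R,3aR,4S,6R,6aR)-4-[(tert-butyldimethylsilyl)oxy]-6-ethyl-3-methylhexahydro-2H-cyclopenta[b]furan-2-one | O=C1[C@H](C)[C@@H]2[C@H](O1)[C@H](CC)C[C@@H]2O[Si](C)(C)C(C)(C)C | intermediate
9 | (3R,3aS,4S,6R,6aR)-6-ethyl-4-hydroxy-3-methylhexahydro-2H-cyclopenta[b]furan-2-one | O=C1[C@H](C)[C@@H]2[C@H](O1)[C@H](CC)C[C@@H]2O | intermediate (not isolated)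
10 | (3R,3aR,6R,6aR)-6-ethyl-3-methyltetrahydro-2H-cyclopenta[b]furan-2,4(3H)-dione | O=C1[C@H](C)[C@@H]2[C@H](O1)[C@H](CC)CC2=O | intermediate
11 | tert-butyl (3R,3aR,5R,6R,6aR)-6-ethyl-3-methyl-2,4-dioxohexahydro-2H-cyclopenta[b]furan-5-carboxylate (C5 epimerisable, drawn trans to ethyl) | O=C1[C@H](C)[C@@H]2[C@H](O1)[C@H](CC)[C@@H](C(=O)OC(C)(C)C)C2=O | intermediate
12 | tert-butyl (3R,3aR,6R,6aR)-6-ethyl-3-methyl-2-oxo-4-(trifluoromethanesulfonyloxy)-3,3a,6,6a-tetrahydro-2H-cyclopenta[b]furan-5-carboxylate | O=C1[C@H](C)[C@@H]2[C@H](O1)[C@H](CC)C(C(=O)OC(C)(C)C)=C2OS(=O)(=O)C(F)(F)F | intermediate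
13 | 2-[(tert-butyldimethylsilyl)oxy]acetaldehyde | O=CCO[Si](C)(C)C(C)(C)C | starting material
14 | (R)-2-methylpropane-2-sulfinamide | CC(C)(C)[S@@](=O)N | starting material
15 | (R,E)-N-{2-[(tert-butyldimethylsilyl)oxy]ethylidene}-2-methylpropane-2-sulfinamide | CC(C)(C)[S@@](=O)/N=C/CO[Si](C)(C)C(C)(C)C | intermediate
16 | 3-methylfuran-2(5H)-one | CC1=CCOC1=O | starting material
17 | tert-butyldimethyl[(3-methylfuran-2-yl)oxy]silane | Cc1ccoc1O[Si](C)(C)C(C)(C)C | intermediate (not isolated)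
18 | (R)-N-[(1S)-2-[(tert-butyldimethylsilyl)oxy]-1-[(2S)-4-methyl-5-oxo-2,5-dihydrofuran-2-yl]ethyl]-2-methylpropane-2-sulfinamide | CC(C)(C)[S@@](=O)N[C@H]([C@@H]1C=C(C)C(=O)O1)CO[Si](C)(C)C(C)(C)C | intermediate
19 | (5S)-5-[(1S)-1-amino-2-hydroxyethyl]-3-methylfuran-2(5H)-one hydrochloride | Cl.N[C@H]([C@@H]1C=C(C)C(=O)O1)CO | intermediate (not isolated)
20 | tert-butyl N-[(1S)-2-hydroxy-1-[(2S)-4-methyl-5-oxo-2,5-dihydrofuran-2-yl]ethyl]carbamate | CC(C)(C)OC(=O)N[C@H]([C@@H]1C=C(C)C(=O)O1)CO | intermediate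
21 | tert-butyl N-[(1S)-2-hydroxy-1-[(2S,4S)-4-methyl-5-oxooxolan-2-yl]ethyl]carbamate | CC(C)(C)OC(=O)N[C@H]([C@@H]1C[C@H](C)C(=O)O1)CO | intermediate
22 | tert-butyl N-[(1R)-2-iodo-1-[(2S,4S)-4-methyl-5-oxooxolan-2-yl]ethyl]carbamate | CC(C)(C)OC(=O)N[C@H]([C@@H]1C[C@H](C)C(=O)O1)CI | intermediate
23 | {(2R)-2-[(tert-butoxycarbonyl)amino]-2-[(2S,4S)-4-methyl-5-oxooxolan-2-yl]ethyl}(iodo)zinc | CC(C)(C)OC(=O)N[C@H]([C@@H]1C[C@H](C)C(=O)O1)C[Zn]I | intermediate (not isolated)
24 | tert-butyl (3R,3aS,6R,6aR)-4-{(3S)-3-[(tert-butoxycarbonyl)amino]-3-[(2S,4S)-4-methyl-5-oxooxolan-2-yl]propanoyl}-6-ethyl-3-methyl-2-oxo-3,3a,6,6a-tetrahydro-2H-cyclopenta[b]furan-5-carboxylate | O=C1[C@H](C)[C@@H]2[C@H](O1)[C@H](CC)C(C(=O)OC(C)(C)C)=C2C(=O)C[C@H](NC(=O)OC(C)(C)C)[C@@H]3C[C@H](C)C(=O)O3 | intermediate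
25 | trimethylsilyl enol ether of the C9 (4-chlorobutyl) conjugate adduct of 24 (enol ether geometry not defined) | O=C1[C@H](C)[C@@H]2[C@H](O1)[C@H](CC)[C@](CCCCCl)(C(=O)OC(C)(C)C)C2=C(O[Si](C)(C)C)C[C@H](NC(=O)OC(C)(C)C)[C@@H]3C[C@H](C)C(=O)O3 | intermediate (not isolated)
26 | tert-butyl (3R,3aR,4S,5S,6R,6aR)-4-{(3S)-3-[(tert-butoxycarbonyl)amino]-3-[(2S,4S)-4-methyl-5-oxooxolan-2-yl]propanoyl}-5-(4-chlorobutyl)-6-ethyl-4-hydroxy-3-methyl-2-oxohexahydro-2H-cyclopenta[b]furan-5-carboxylate | O=C1[C@H](C)[C@@H]2[C@H](O1)[C@H](CC)[C@](CCCCCl)(C(=O)OC(C)(C)C)[C@]2(O)C(=O)C[C@H](NC(=O)OC(C)(C)C)[C@@H]3C[C@H](C)C(=O)O3 | intermediate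
27 | tert-butyl (3R,3aR,4S,6S,7R,7aR)-4-{(2S)-2-[(tert-butoxycarbonyl)amino]-2-[(2S,4S)-4-methyl-5-oxooxolan-2-yl]ethyl}-6-(4-chlorobutyl)-7-ethyl-4-hydroxy-3-methyl-2,5-dioxooctahydro-1-benzofuran-6-carboxylate | O=C1[C@H](C)[C@@H]2[C@H](O1)[C@H](CC)[C@](CCCCCl)(C(=O)OC(C)(C)C)C(=O)[C@]2(O)C[C@H](NC(=O)OC(C)(C)C)[C@@H]3C[C@H](C)C(=O)O3 | intermediate
28 | trifluoroacetate salt of (3R,3aR,4S,6S,7R,7aR)-4-{(2S)-2-amino-2-[(2S,4S)-4-methyl-5-oxooxolan-2-yl]ethyl}-6-(4-chlorobutyl)-7-ethyl-4-hydroxy-3-methyl-2,5-dioxooctahydro-1-benzofuran-6-carboxylic acid | O=C1[C@H](C)[C@@H]2[C@H](O1)[C@H](CC)[C@](CCCCCl)(C(O)=O)C(=O)[C@]2(O)C[C@H](N)[C@@H]3C[C@H](C)C(=O)O3.OC(=O)C(F)(F)F | intermediate (not isolated)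
29 | tricyclic hydroxy 1-pyrroline (N4=C9a imine; 1S,3S,10R,11R,12R,13R,18S,20S; C9 carrying the 4-chlorobutyl chain, both C9 epimers) | O=C1[C@H](C)[C@@H]2[C@H](O1)[C@H](CC)C(CCCCCl)C3=N[C@H]([C@@H]4C[C@H](C)C(=O)O4)C[C@]23O | intermediate (not isolated)
30 | target alkaloid CNP0179500.2, (1S,3S,10R,11R,12R,13R,18S,20S)-1-hydroxy-9,9a-didehydro stenine-type pentacycle with the C3 methylbutyrolactone | CC[C@@H]1C2=C3N(CCCC2)[C@H]([C@@H]2C[C@H](C)C(=O)O2)C[C@]3(O)[C@H]2[C@@H]1OC(=O)[C@@H]2C | target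

**Totals.** Total step count: 16. Longest linear sequence: 11 steps (steps 1–7 and 13–16); the side-chain fragment takes steps 8–12.

**Steps most likely to fail**

1. Step 15 (key step). Retro-aldol cleavage of the C9a–C9 bond in the aluminium alkoxide, expelling the ester enolate, may outrun the 1,2-shift. Alternatively the chelate may not form at the crowded carbinol, so that migration stalls. The fallback removes the free alkoxide and changes the mode of activation. It sets out from 26: silylation of the tertiary hydroxyl with 1-(trimethylsilyl)imidazole gives the α-trimethylsilyloxy ketone F1. A bulky monodentate aluminium Lewis acid, MeAl(OC6H2-4-Br-2,6-tBu2)2, in CH2Cl2 at −78 to −20 °C then promotes the acyloin rearrangement of the α-silyloxy ketone with O-to-O silyl transfer. The two oxygens must be syn for that transfer, so the steric course should be unchanged, and the product is the ring-enlarged silyl ether F2. Mild acidic methanolysis (citric acid, MeOH) returns to the route at 27.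

2. Step 14. The organocopper reagent may fail to add to the tetrasubstituted, doubly acylated alkene, or may instead add 1,2 or deprotonate C10 with loss of the lactone oxygen. Epoxidation of the silyl enol ether next to the new quaternary centre may also lose facial selectivity. The fallback separates hydroxylation from chain introduction. It sets out from 24: copper hydride conjugate reduction ([(Ph3P)CuH]6 cat., Me2PhSiH) and Rubottom oxidation of the resulting silyl enol ether (mCPBA, then citric acid/MeOH) give the chain-free ketol F3, with hydride and oxygen both delivered on the convex face. Al(OtBu)3 in toluene then effects the same ring enlargement, C9 still being deactivated by its ester, to give the β-keto ester F4. Alkylation of F4 with 1-chloro-4-iodobutane and Cs2CO3 in DMF, on the convex face anti to the ethyl group, returns to the route at 27.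

3. Step 13. CO insertion may be slower than direct transmetalation, giving the non-carbonylated coupling product, or the zinc reagent may be lost by β-elimination of the carbamate before it couples. The fallback fixes the carbonyl group first. It sets out from 12: thiocarbonylation (Pd(OAc)2, Xantphos, CO, EtSH, Et3N) gives the S-ethyl thioester F5. Fukuyama coupling of F5 with the organozinc iodide 23 (PdCl2(PPh3)2, THF/toluene, rt) returns to the route at 24.

**Further compounds**

F1 | step 15 | α-trimethylsilyloxy ketone, the O-trimethylsilyl ether of 26 | O=C1[C@H](C)[C@@H]2[C@H](O1)[C@H](CC)[C@](CCCCCl)(C(=O)OC(C)(C)C)[C@]2(O[Si](C)(C)C)C(=O)C[C@H](NC(=O)OC(C)(C)C)[C@@H]3C[C@H](C)C(=O)O3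
F2 | step 15 | ring-enlarged silyl ether, the O-trimethylsilyl ether of 27 | O=C1[C@H](C)[C@@H]2[C@H](O1)[C@H](CC)[C@](CCCCCl)(C(=O)OC(C)(C)C)C(=O)[C@]2(O[Si](C)(C)C)C[C@H](NC(=O)OC(C)(C)C)[C@@H]3C[C@H](C)C(=O)O3
F3 | step 14 | chain-free ketol, tert-butyl (3R,3aR,4S,5S,6R,6aR)-4-{(3S)-3-[(tert-butoxycarbonyl)amino]-3-[(2S,4S)-4-methyl-5-oxooxolan-2-yl]propanoyl}-6-ethyl-4-hydroxy-3-methyl-2-oxohexahydro-2H-cyclopenta[b]furan-5-carboxylate | O=C1[C@H](C)[C@@H]2[C@H](O1)[C@H](CC)[C@H](C(=O)OC(C)(C)C)[C@]2(O)C(=O)C[C@H](NC(=O)OC(C)(C)C)[C@@H]3C[C@H](C)C(=O)O3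
F4 | step 14 | ring-enlarged β-keto ester, tert-butyl (3R,3aR,4S,6S,7R,7aR)-4-{(2S)-2-[(tert-butoxycarbonyl)amino]-2-[(2S,4S)-4-methyl-5-oxooxolan-2-yl]ethyl}-7-ethyl-4-hydroxy-3-methyl-2,5-dioxooctahydro-1-benzofuran-6-carboxylate (C6 epimerisable) | O=C1[C@H](C)[C@@H]2[C@H](O1)[C@H](CC)[C@H](C(=O)OC(C)(C)C)C(=O)[C@]2(O)C[C@H](NC(=O)OC(C)(C)C)[C@@H]3C[C@H](C)C(=O)O3
F5 | step 13 | S-ethyl thioester, tert-butyl (3R,3aS,6R,6aR)-6-ethyl-4-[(ethylsulfanyl)carbonyl]-3-methyl-2-oxo-3,3a,6,6a-tetrahydro-2H-cyclopenta[b]furan-5-carboxylate | O=C1[C@H](C)[C@@H]2[C@H](O1)[C@H](CC)C(C(=O)OC(C)(C)C)=C2C(=O)SCC
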